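The retrosynthesis cuts C12–C13 (diene head) and C11=C12 first, then the two ring B bonds C9–C10 and C7–C8 in one [4+2] step. The C8 hydroxyl is carried as a C–B bond, and the diene carries an ethoxy group on C6 that is deleted after use.
In the forward direction, ring A is made first from 2-methylcyclohexane-1,3-dione as a trans-fused acetonide enol triflate and joined to a 1-ethoxyvinyl unit. Ring B then closes by Diels–Alder addition of a cis β-boryl crotonate, and the side chain is joined last by hydroboration and Suzuki coupling with chloroprene.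
Stereochemistry: C4 comes from a Corey–Bakshi–Shibata desymmetrisation, and C3 from an Evans–Tishchenko hydride relay (anti to the relay hydroxyl, hence trans to the hydroxymethyl arm). C10 comes from dienophile attack anti to the axial C4 methyl. C8 and C9 come from the endo mode of the cis dienophile, with C–B oxidation under retention. C5 comes from protonation and equilibration of the C6 ketone to the trans-decalin.
Key step: step 13
Remark on the chemistry: labdane numbering is used for the bicyclic compounds; the hydroxymethyl group on C4 is taken as the substituent trans to the C10 methyl, and the C9 side chain as cis to the C8 hydroxyl, as the target SMILES requires.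

Step 1
Reactants: 1 2-methylcyclohexane-1,3-dione
Product: 2 2-(hydroxymethyl)-2-methylcyclohexane-1,3-dione
Conditions: 37% aq. CH2O, H2O, rt
Reagents that add atoms: formaldehyde C=O
Why: Aldol addition of the enolised 1,3-dione to formaldehyde takes place at its only nucleophilic carbon and gives the still achiral quaternary carbon that becomes C4; no stereocenter is formed.

Step 2
Reactants: 2 hydroxymethyl dione
Product: 3 2-{[tert-butyl(dimethyl)silyl]oxymethyl}-2-methylcyclohexane-1,3-dione
Conditions: TBSCl, imidazole, DMF, 0 °C → rt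
Reagents that add atoms: tert-butyldimethylsilyl chloride CC(C)(C)[Si](C)(C)Cl
Why: Silylation of a primary alcohol under non-enolising conditions blocks retro-aldol loss of formaldehyde and makes the oxymethyl arm the larger of the two groups on the prochiral carbon.

Step 3
Reactants: 3 silyl ether dione
Product: 4 (2R,3R)-2-{[tert-butyl(dimethyl)silyl]oxymethyl}-3-hydroxy-2-methylcyclohexan-1-one (hydroxyl cis to CH2OTBS)
Conditions: (S)-1-methyl-3,3-diphenyltetrahydro-1H,3H-pyrrolo[1,2-c][1,3,2]oxazaborole (0.3 equiv), catecholborane, toluene, −60 °C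
Reagents that add atoms: none
Why: Corey–Bakshi–Shibata reduction used as a desymmetrisation of a 2,2-disubstituted 1,3-dione: the (S)-oxazaborolidine should fix the carbinol as R, and hydride should enter the carbonyl whose matched face lies anti to the larger CH2OTBS group, so the hydroxyl ends cis to CH2OTBS and the quaternary carbon (future C4) is set as R.

Step 4
Reactants: 4 hydroxy ketone
Product: 5 (1R,2S,3R)-2-{[tert-butyl(dimethyl)silyl]oxymethyl}-3-hydroxy-2-methylcyclohexyl benzoate (free hydroxyl trans to both the benzoate and CH2OTBS)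
Conditions: PhCHO (4 equiv), SmI2 (0.3 equiv), THF, −10 °C
Reagents that add atoms: benzaldehyde O=Cc1ccccc1
Why: Evans–Tishchenko reduction: the samarium-bound hemiacetal of the hydroxyl with benzaldehyde should pass hydride intramolecularly to the 1,3-related ketone through a six-membered transition state, so the new carbinol (future C3, R) is anti to the relay oxygen and therefore trans to the oxymethyl arm, and the relay oxygen leaves the step already protected as its benzoate.

Step 5
Reactants: 5 hydroxy benzoate
Product: 7 (4aS,5R,8aR)-2,2,4a-trimethylhexahydro-4H-1,3-benzodioxin-5-yl benzoate (trans-fused acetonide), via desilylated diol benzoate 6 (not isolated)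
Conditions: CSA (0.1 equiv), MeOH, 0 °C → rt; evaporate; then Me2C(OMe)2, acetone, rt
Reagents that add atoms: 2,2-dimethoxypropane COC(C)(C)OC
Why: Acid methanolysis of the primary silyl ether is followed by acid-catalysed acetalisation; only the free secondary hydroxyl, trans to the hydroxymethyl group, can close the 1,3-dioxane, which is therefore trans-fused with the C4 methyl axial, and no stereocenter changes.

Step 6
Reactants: 7 acetonide benzoate
Product: 8 (4aR,5R,8aR)-2,2,4a-trimethylhexahydro-4H-1,3-benzodioxin-5-ol
Conditions: K2CO3, MeOH, 40 °C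
Reagents that add atoms: none
Why: Base-catalysed transesterification (methanolysis) of the benzoate leaves the base-stable acetonide and all stereocenters untouched.

Step 7
Reactants: 8 acetonide alcohol
Product: 9 (4aS,8aR)-2,2,4a-trimethylhexahydro-4H-1,3-benzodioxin-5(4aH)-one
Conditions: Dess–Martin periodinane, NaHCO3, CH2Cl2, rt
Reagents that add atoms: none
Why: Dess–Martin oxidation turns the relay carbinol into the future C5 ketone; the neighbouring quaternary carbon cannot epimerise, so the C3/C4 pair set in steps 3 and 4 is kept.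

Step 8
Reactants: 9 acetonide ketone
Product: 11 (4aS,8aR)-2,2,4a,6-tetramethylhexahydro-4H-1,3-benzodioxin-5(4aH)-one as a mixture of C6 epimers, via lithium enolate 10 (not isolated)
Conditions: LiN(i-Pr)2, THF, −78 °C; then MeI, −78 → −20 °C
Reagents that add atoms: iodomethane CI
Why: Enolate alkylation: the ketone has a single enolisable α-carbon (future C10), so methylation is regiospecific, and the new stereocenter is of no consequence because it becomes sp2 in step 9.

Step 9
Reactants: 11 methyl ketone
Product: 13 (4aS,8aR)-2,2,4a,6-tetramethyl-4a,7,8,8a-tetrahydro-4H-1,3-benzodioxin-5-yl trifluoromethanesulfonate, via potassium enolate 12 (not isolated)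
Conditions: KN(SiMe3)2, THF, −78 °C; then PhNTf2, −78 → 0 °C
Reagents that add atoms: N-phenylbis(trifluoromethanesulfonimide) O=S(=O)(N(c1ccccc1)S(=O)(=O)C(F)(F)F)C(F)(F)F
Why: Enol triflate formation by O-sulfonylation of the only possible enolate should give the tetrasubstituted C5=C10 enol triflate and erase the C10 epimer mixture.

Step 10
Reactants: 13 enol triflate; 14 tributyl(1-ethoxyvinyl)stannane
Product: 15 (4aS,8aR)-5-(1-ethoxyethenyl)-2,2,4a,6-tetramethyl-4a,7,8,8a-tetrahydro-4H-1,3-benzodioxine (ring A 2-ethoxydiene spanning C10, C5, C6 and C7)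
Conditions: Pd(PPh3)4 (5 mol %), LiCl, CuI (10 mol %), 1,4-dioxane, 80 °C; chromatography on Et3N-washed silica
Reagents that add atoms: none
Why: Stille coupling of an enol triflate with an α-alkoxyvinylstannane, in which chloride and CuI speed transmetalation at the hindered tetrasubstituted carbon; no stereocenter is involved.

Step 11
Reactants: 16 methyl but-2-ynoate
Product: 17 methyl (2Z)-3-iodobut-2-enoate
Conditions: NaI, AcOH, 115 °C
Reagents that add atoms: sodium iodide [Na+].[I-]
Why: Hydroiodination of an ynoate by conjugate addition of iodide and anti protonation should give the Z isomer with iodine cis to the ester.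

Step 12
Reactants: 17 iodo ester
Product: 18 methyl (2E)-3-(4,4,5,5-tetramethyl-1,3,2-dioxaborolan-2-yl)but-2-enoate (this boryl group is written Bpin below; boron cis to the ester)
Conditions: B2pin2, PdCl2(PPh3)2 (3 mol %), PPh3, KOPh, toluene, 50 °C
Reagents that add atoms: bis(pinacolato)diboron CC1(C)OB(B2OC(C)(C)C(C)(C)O2)OC1(C)C
Why: Miyaura borylation of an alkenyl iodide, in which oxidative addition and reductive elimination both go with retention, so boron takes the place of iodine cis to the ester.

Step 13
Reactants: 15 ring A 2-ethoxydiene; 18 cis β-boryl crotonate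
Product: 19 Diels–Alder adduct: ring B cyclohexene with the C5=C6 enol ether (6-OEt), C8(CH3)(Bpin), C9(H)(CO2CH3) and C10(CH3), fused to the ring A acetonide; (3R,4S,8R,9S,10S), ester and boron cis to each other and anti to the methyls on C8 and C10
Conditions: CH2Cl2 (2 M), 14 kbar, 40 °C, 72 h, BHT and K2CO3 (traces)
Reagents that add atoms: none
Why: Normal-demand Diels–Alder reaction, concerted but asynchronous: the ethoxy group puts the largest HOMO coefficient on C7, which bonds first to the ester β-carbon C8, while the hindered terminus C10 closes on the CH carbon C9, so electronic and steric demands give the same regiochemistry. The closest known reaction types are the [4+2] additions of 1-vinyl-2-methylcyclohexene and 2-alkoxy dienes to β-substituted acrylates and of 3-borylacrylates to dienes; high pressure is chosen because the strongly negative activation volume should offset the crowding without heat (risk of 1,5-hydrogen shift from the inside methyl) or Lewis acid (loss of the enol ether and acetonide). Ring B closes as a six-membered carbocycle by suprafacial–suprafacial [4+2] closure, forming C9–C10 and C7–C8 and leaving the C5=C6 enol ether. C10 is controlled by the trans-fused acetonide, which holds the C4 methyl axial over one diene face so that the dienophile adds to the other face and the C10 methyl ends syn to the C4 methyl. C9 and C8 are controlled by the endo mode and the cis geometry of the dienophile: ester and boron sit under the diene and end anti to the C10 methyl, while H9 and the crotonate methyl take the exo positions and end syn to it. The step needs endo and facial selectivity; the first is secured by secondary overlap of the ester together with the small exo hydrogen next to the crowded C10, the second by the axial C4 methyl.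

Step 14
Reactants: 19 Diels–Alder adduct
Product: 20 6-ketone: as 19 but with C6=O and C5–H (H5 anti to the C10 methyl, trans-decalin); 8-Bpin, 9-CO2CH3 and the acetonide unchanged
Conditions: TsOH·H2O (0.1 equiv), acetone/H2O 20:1, rt; NaHCO3 quench
Reagents that add atoms: water O
Why: Enol ether hydrolysis: C5 should be protonated on the face away from the axial methyls on C4 and C10, which gives the trans ring fusion directly, and acid-catalysed enolisation toward C5 lets any cis isomer drain to the more stable trans-decalone, while acetone as solvent keeps the acetonide and the ester-bearing C9 is not enolised.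

Step 15
Reactants: 20 6-ketone
Product: 22 enol triflate of 20 toward C7 [C6(OTf)=C7; otherwise as 20], via potassium enolate 21 (not isolated)
Conditions: KN(SiMe3)2, THF, −78 °C; then PhNTf2, −78 → 0 °C
Reagents that add atoms: N-phenylbis(trifluoromethanesulfonimide) O=S(=O)(N(c1ccccc1)S(=O)(=O)C(F)(F)F)C(F)(F)F
Why: Kinetic enolisation and O-triflation (enol triflate formation): the C7 methylene should be deprotonated in preference to the C5 methine flanked by two quaternary carbons, so C5 keeps its configuration and no nucleophile has to add to the crowded C6 carbonyl.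

Step 16
Reactants: 22 enol triflate
Product: 24 methyl ester with C6 and C7 as methylenes [9-CO2CH3 and 8-Bpin cis; trans-decalin; acetonide], via alkene boronate 23 (not isolated)
Conditions: H2 (3 atm), PtO2, NaHCO3, EtOAc, rt
Reagents that add atoms: none
Why: Catalytic hydrogenolysis of the vinyl C–OTf bond and hydrogenation of the resulting disubstituted alkene delete the C6 oxygen; C6 and C7 become methylenes, so no stereocenter is formed, and the tertiary boronate should be inert.

Step 17
Reactants: 24 saturated ester
Product: 25 primary alcohol (9-CH2OH, C11) with 8-Bpin, otherwise as 24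
Conditions: i-Bu2AlH (3 equiv), CH2Cl2, −78 → 0 °C; aq. potassium sodium tartrate
Reagents that add atoms: none
Why: Ester reduction with diisobutylaluminium hydride, which tolerates the hindered pinacol boronate and does not enolise C9.

Step 18
Reactants: 25 primary alcohol
Product: 26 aldehyde (9-CHO) with 8-Bpin, otherwise as 24
Conditions: Dess–Martin periodinane, NaHCO3, CH2Cl2, 0 °C → rt
Reagents that add atoms: none
Why: Dess–Martin oxidation under buffered, non-basic conditions should give the aldehyde without epimerising the axial C9 substituent, and because boron still stands in for the C8 hydroxyl no β-hydroxy aldehyde prone to retro-aldol cleavage or dehydration is formed.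

Step 19
Reactants: 26 aldehyde
Product: 27 9-vinyl compound (C11=C12) with 8-Bpin, otherwise as 24
Conditions: Ph3PCH3Br, KN(SiMe3)2, THF, 0 °C; then 26, −78 → 0 °C
Reagents that add atoms: methyltriphenylphosphonium bromide C[P+](c1ccccc1)(c1ccccc1)c1ccccc1.[Br-]
Why: Wittig methylenation: the small, strongly nucleophilic ylide should add to the aldehyde at low temperature faster than it deprotonates C9, so the C9 configuration is kept.

Step 20
Reactants: 27 9-vinyl compound; 28 chloroprene (2-chlorobuta-1,3-diene)
Product: 31 8-hydroxy labda-13(16),14-diene acetonide [8-OH cis to the C9 side chain; 3-O and 4-CH2O as acetonide], via alkylborane adduct 29 (not isolated), via boronate diene 30 (not isolated)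
Conditions: 9-BBN, THF, rt → 50 °C; then 28, Pd(OAc)2 (5 mol %), SPhos (10 mol %), aq. K3PO4, THF, 50 °C; then aq. NaOH, 30% H2O2, 0 °C → rt
Reagents that add atoms: 9-borabicyclo[3.3.1]nonane B1C2CCCC1CCC2 (its boron stays only in 29); hydrogen peroxide OO
Why: Anti-Markovnikov hydroboration of the vinyl group, B-alkyl Suzuki–Miyaura coupling with the alkenyl chloride (oxidative addition helped by the electron-rich biaryl phosphine, while the tertiary pinacol boronate does not transmetalate) and alkaline peroxide oxidation of the remaining C8–B bond, which goes with retention and so places the C8 hydroxyl cis to the C9 side chain and anti to the methyls on C8 and C10.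

Step 21
Reactants: 31 diene acetonide
Product: 32 triol: labda-13(16),14-diene with 3-OH, 4-CH2OH and 8-OH
Conditions: PPTS, MeOH, 45 °C
Reagents that add atoms: none
Why: Acid-catalysed transacetalisation removes the acetonide under conditions mild enough for the 2-substituted diene and the tertiary alcohol.

Step 22
Reactants: 32 triol
Product: 33 primary tert-butyldimethylsilyl ether of 32 (4-CH2OTBS; 3-OH and 8-OH free)
Conditions: TBSCl (1.1 equiv), imidazole, CH2Cl2, 0 °C
Reagents that add atoms: tert-butyldimethylsilyl chloride CC(C)(C)[Si](C)(C)Cl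
Why: Selective silylation: the primary hydroxyl should react far faster than the secondary C3 and tertiary C8 hydroxyls.

Step 23
Reactants: 33 silyl ether diol
Product: 34 3-acetate of 33 (3-OAc, 4-CH2OTBS, 8-OH)
Conditions: Ac2O, pyridine, DMAP (cat.), CH2Cl2, rt
Reagents that add atoms: acetic anhydride CC(=O)OC(C)=O
Why: DMAP-catalysed acetylation of the secondary C3 hydroxyl; the tertiary C8 hydroxyl, flanked by a quaternary and a branched carbon, should stay free.

Step 24
Reactants: 34 acetate silyl ether
Product: 35 target CNP0313672.1, (3R,4S,5S,8S,9R,10R)-3-acetoxy-8-hydroxylabda-13(16),14-diene bearing CH2OH on C4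
Conditions: HF·pyridine, pyridine/THF, 0 °C → rt
Reagents that add atoms: none
Why: Fluoride desilylation under buffered, slightly acidic conditions should free the primary hydroxyl without acetyl migration from O3 and without harming the diene.

Compound list
1 | 2-methylcyclohexane-1,3-dione | CC1C(=O)CCCC1=O | starting material
2 | 2-(hydroxymethyl)-2-methylcyclohexane-1,3-dione | CC1(CO)C(=O)CCCC1=O | intermediate
3 | 2-{[tert-butyl(dimethyl)silyl]oxymethyl}-2-methylcyclohexane-1,3-dione | CC1(CO[Si](C)(C)C(C)(C)C)C(=O)CCCC1=O | intermediate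
4 | (2R,3R)-2-{[tert-butyl(dimethyl)silyl]oxymethyl}-3-hydroxy-2-methylcyclohexan-1-one | O=C1CCC[C@@H](O)[C@@]1(C)CO[Si](C)(C)C(C)(C)C | intermediate
5 | (1R,2S,3R)-2-{[tert-butyl(dimethyl)silyl]oxymethyl}-3-hydroxy-2-methylcyclohexyl benzoate | O[C@@H]1CCC[C@@H](OC(=O)c2ccccc2)[C@@]1(C)CO[Si](C)(C)C(C)(C)C | intermediate
6 | (1R,2S,3R)-3-hydroxy-2-(hydroxymethyl)-2-methylcyclohexyl benzoate (not isolated) | O[C@@H]1CCC[C@@H](OC(=O)c2ccccc2)[C@@]1(C)CO | intermediate
7 | (4aS,5R,8aR)-2,2,4a-trimethylhexahydro-4H-1,3-benzodioxin-5-yl benzoate | O=C(O[C@@H]1CCC[C@H]2OC(C)(C)OC[C@]12C)c1ccccc1 | intermediate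
8 | (4aR,5R,8aR)-2,2,4a-trimethylhexahydro-4H-1,3-benzodioxin-5-ol | O[C@@H]1CCC[C@H]2OC(C)(C)OC[C@]12C | intermediate
9 | (4aS,8aR)-2,2,4a-trimethylhexahydro-4H-1,3-benzodioxin-5(4aH)-one | O=C1CCC[C@H]2OC(C)(C)OC[C@]12C | intermediate
10 | lithium enolate of 9 (not isolated) | [Li]OC1=CCC[C@H]2OC(C)(C)OC[C@]12C | intermediate
11 | (4aS,8aR)-2,2,4a,6-tetramethylhexahydro-4H-1,3-benzodioxin-5(4aH)-one, both C6 epimers | O=C1C(C)CC[C@H]2OC(C)(C)OC[C@]12C | intermediate
12 | potassium enolate of 11 (not isolated) | [K]OC1=C(C)CC[C@H]2OC(C)(C)OC[C@]12C | intermediate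
13 | (4aS,8aR)-2,2,4a,6-tetramethyl-4a,7,8,8a-tetrahydro-4H-1,3-benzodioxin-5-yl trifluoromethanesulfonate | FC(F)(F)S(=O)(=O)OC1=C(C)CC[C@H]2OC(C)(C)OC[C@]12C | intermediate
14 | tributyl(1-ethoxyvinyl)stannane | C=C(OCC)[Sn](CCCC)(CCCC)CCCC | starting material
15 | (4aS,8aR)-5-(1-ethoxyethenyl)-2,2,4a,6-tetramethyl-4a,7,8,8a-tetrahydro-4H-1,3-benzodioxine | CCOC(=C)C1=C(C)CC[C@H]2OC(C)(C)OC[C@]12C | intermediate
16 | methyl but-2-ynoate | CC#CC(=O)OC | starting material
17 | methyl (2Z)-3-iodobut-2-enoate | C/C(I)=C/C(=O)OC | intermediate
18 | methyl (2E)-3-(4,4,5,5-tetramethyl-1,3,2-dioxaborolan-2-yl)but-2-enoate | C/C(B1OC(C)(C)C(C)(C)O1)=C/C(=O)OC | intermediate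
19 | Diels–Alder adduct, (3R,4S,8R,9S,10S): 6-ethoxy-5-ene, 8-Bpin, 9-CO2CH3, ring A acetonide | COC(=O)[C@@H]1[C@]2(C)CC[C@H]3OC(C)(C)OC[C@]3(C)C2=C(OCC)C[C@]1(C)B4OC(C)(C)C(C)(C)O4 | intermediate
20 | 6-ketone, trans-decalin (H5 anti to the C10 methyl), 8-Bpin, 9-CO2CH3, acetonide | COC(=O)[C@@H]1[C@]2(C)CC[C@H]3OC(C)(C)OC[C@]3(C)[C@H]2C(=O)C[C@]1(C)B4OC(C)(C)C(C)(C)O4 | intermediate
21 | potassium enolate of 20 toward C7 (not isolated) | COC(=O)[C@@H]1[C@]2(C)CC[C@H]3OC(C)(C)OC[C@]3(C)[C@H]2C(O[K])=C[C@]1(C)B4OC(C)(C)C(C)(C)O4 | intermediate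
22 | 6-en-6-yl triflate of 20 | COC(=O)[C@@H]1[C@]2(C)CC[C@H]3OC(C)(C)OC[C@]3(C)[C@H]2C(OS(=O)(=O)C(F)(F)F)=C[C@]1(C)B4OC(C)(C)C(C)(C)O4 | intermediate
23 | 6-ene with 8-Bpin and 9-CO2CH3 (not isolated) | COC(=O)[C@@H]1[C@]2(C)CC[C@H]3OC(C)(C)OC[C@]3(C)[C@H]2C=C[C@]1(C)B4OC(C)(C)C(C)(C)O4 | intermediate
24 | saturated methyl ester, 8-Bpin cis to 9-CO2CH3, trans-decalin, acetonide | COC(=O)[C@@H]1[C@]2(C)CC[C@H]3OC(C)(C)OC[C@]3(C)[C@H]2CC[C@]1(C)B4OC(C)(C)C(C)(C)O4 | intermediate
25 | primary alcohol (9-CH2OH), 8-Bpin, acetonide | OC[C@@H]1[C@]2(C)CC[C@H]3OC(C)(C)OC[C@]3(C)[C@H]2CC[C@]1(C)B4OC(C)(C)C(C)(C)O4 | intermediate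
26 | aldehyde (9-CHO), 8-Bpin, acetonide | O=C[C@@H]1[C@]2(C)CC[C@H]3OC(C)(C)OC[C@]3(C)[C@H]2CC[C@]1(C)B4OC(C)(C)C(C)(C)O4 | intermediate
27 | 9-vinyl compound, 8-Bpin, acetonide | C=C[C@@H]1[C@]2(C)CC[C@H]3OC(C)(C)OC[C@]3(C)[C@H]2CC[C@]1(C)B4OC(C)(C)C(C)(C)O4 | intermediate
28 | chloroprene (2-chlorobuta-1,3-diene) | C=CC(Cl)=C | starting material
29 | B-alkyl-9-BBN adduct at C12 (not isolated) | C1CCC2CCCC1B2CC[C@@H]1[C@]2(C)CC[C@H]3OC(C)(C)OC[C@]3(C)[C@H]2CC[C@]1(C)B4OC(C)(C)C(C)(C)O4 | intermediate
30 | 8-Bpin labda-13(16),14-diene acetonide (not isolated) | C=CC(=C)CC[C@@H]1[C@]2(C)CC[C@H]3OC(C)(C)OC[C@]3(C)[C@H]2CC[C@]1(C)B4OC(C)(C)C(C)(C)O4 | intermediate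
31 | 8-hydroxy labda-13(16),14-diene acetonide | C=CC(=C)CC[C@@H]1[C@]2(C)CC[C@H]3OC(C)(C)OC[C@]3(C)[C@H]2CC[C@]1(C)O | intermediate
32 | triol (3-OH, 4-CH2OH, 8-OH) | C=CC(=C)CC[C@@H]1[C@]2(C)CC[C@@H](O)[C@](C)(CO)[C@H]2CC[C@]1(C)O | intermediate
33 | primary TBS ether of 32 | C=CC(=C)CC[C@@H]1[C@]2(C)CC[C@@H](O)[C@](C)(CO[Si](C)(C)C(C)(C)C)[C@H]2CC[C@]1(C)O | intermediate
34 | 3-acetate of 33 | C=CC(=C)CC[C@@H]1[C@]2(C)CC[C@@H](OC(C)=O)[C@](C)(CO[Si](C)(C)C(C)(C)C)[C@H]2CC[C@]1(C)O | intermediate
35 | CNP0313672.1, (3R,4S,5S,8S,9R,10R) | C=CC(=C)CC[C@@H]1[C@]2(C)CC[C@@H](OC(C)=O)[C@](C)(CO)[C@H]2CC[C@]1(C)O | target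

Total step count: 24. Longest linear sequence: 22 steps (steps 1–10 and 13–24); steps 11 and 12 make the dienophile.

Steps most likely to fail

Step 13. The cycloaddition may stall because a tetrasubstituted diene terminus has to meet a trisubstituted dienophile, or the endo and facial preference may erode at the pressure and time needed. The fallback sets out from 15 and returns at 20; it replaces the concerted step by an anionic double Michael annulation. Mild hydrolysis of 15 (oxalic acid on wet silica) gives the methyl ketone enone F1. Its kinetic cross-conjugated lithium dienolate (LiN(i-Pr)2, THF, −78 °C) should add through C7 to the β-carbon of 18, and the ester enolate so formed should close on C10 of the enone through a lithium-bridged, endo-like arrangement, making the same two bonds stepwise. Protonation of the resulting C5 enolate from the face away from the axial methyls gives ketone 20, and the route resumes at step 15.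

Step 20. Oxidative addition into the chlorodiene may be slow relative to protodeboronation of the alkylborane, and chloroprene may oligomerise at the coupling temperature. The fallback sets out from 27 and returns at 31; it reverses the polarity of the C12–C13 bond formation. Hydroboration of 27 with 9-BBN and direct alkaline peroxide work-up oxidises both C–B bonds and gives the primary/tertiary diol F2. Appel-type iodination (I2, PPh3, imidazole) converts only the primary hydroxyl into the iodide F3. Buta-1,3-dien-2-ylmagnesium chloride F4, made from chloroprene 28 and magnesium (ZnCl2-activated, THF), is then coupled with F3 under Li2CuCl4 catalysis, one extra equivalent of the Grignard reagent being spent on the tertiary hydroxyl, to give 31.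

Step 4. The transannular hydride shift may be slow in a hemiacetal held on a ring next to a quaternary carbon, which would leave room for acyl-transfer and aldol-type side reactions. The fallback sets out from 4 and returns at 6; it separates protection from reduction. Benzoylation of 4 (BzCl, pyridine, DMAP) gives the keto benzoate F5, and HF·pyridine removes the silyl group to give the hydroxymethyl ketone F6. An Evans–Saksena reduction (Me4NBH(OAc)3, MeCN/AcOH, −30 °C) should then deliver hydride from the alkoxyborohydride of the primary hydroxyl to the carbonyl face on its own side, giving diol benzoate 6 with the new hydroxyl trans to the hydroxymethyl group. Acetalisation as in the second operation of step 5 gives 7.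

Further compounds
F1 | step 13 | 1-[(4aS,8aR)-2,2,4a,6-tetramethyl-4a,7,8,8a-tetrahydro-4H-1,3-benzodioxin-5-yl]ethan-1-one | CC(=O)C1=C(C)CC[C@H]2OC(C)(C)OC[C@]12C
F2 | step 20 | 12,8-diol (9-CH2CH2OH, 8-OH) with ring A acetonide | OCC[C@@H]1[C@]2(C)CC[C@H]3OC(C)(C)OC[C@]3(C)[C@H]2CC[C@]1(C)O
F3 | step 20 | 12-iodide (9-CH2CH2I, 8-OH) with ring A acetonide | ICC[C@@H]1[C@]2(C)CC[C@H]3OC(C)(C)OC[C@]3(C)[C@H]2CC[C@]1(C)O
F4 | step 20 | buta-1,3-dien-2-ylmagnesium chloride | C=CC(=C)[Mg]Cl
F5 | step 4 | (1R,2R)-2-{[tert-butyl(dimethyl)silyl]oxymethyl}-2-methyl-3-oxocyclohexyl benzoate | O=C1CCC[C@@H](OC(=O)c2ccccc2)[C@@]1(C)CO[Si](C)(C)C(C)(C)C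
F6 | step 4 | (1R,2R)-2-(hydroxymethyl)-2-methyl-3-oxocyclohexyl benzoate | O=C1CCC[C@@H](OC(=O)c2ccccc2)[C@@]1(C)CO
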